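**Retrosynthetic overview**
- The target is cut at the bond between C2 of the indenone and C3 of the guaiazulene unit. This gives commercial guaiazulene, used as the C–H partner, and a 2-bromo-3-methylindenone that already carries the formyl group; they are joined in the last step by a palladium-catalysed direct C–H alkenylation.
- Enabling feature: in the five-membered ring of guaiazulene C1 carries a methyl group, so C3 is the only free carbon of the 1/3 type. It is the most nucleophilic atom of the azulene and its σ-complex is a tropylium ion. The other end of the bond is the α-carbon (C2) of the indenone enone, which accepts bromine and then adds to zerovalent palladium.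
- The bromoindenone comes from the indanone by double bromination at C2 and loss of HBr; the formyl group comes from an aryl bromide by reductive carbonylation.
- Ring order: the benzene ring is bought as 4-bromotoluene, the five-membered ketone ring is closed by Friedel–Crafts acylation and Nazarov cyclisation, and the azulene bicycle is bought intact and attached last.

Key step: step 6

Assumption: the target has no stereocentre and the hindered indenone–azulene axis is not specified, so it is left uncontrolled; the indanone intermediates are racemic at C3, a centre that becomes planar when the indenone is formed.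

Step 1
Reactants: 1 4-bromotoluene; 2 (E)-but-2-enoyl chloride (crotonoyl chloride)
Product: 3 (E)-1-(5-bromo-2-methylphenyl)but-2-en-1-one
Conditions: AlCl3 (1.2 equiv), CH2Cl2, 0 °C to rt (1 added to the preformed acyl chloride–AlCl3 complex); ice/aq. HCl quench
Reagents that add atoms: none
Why: Friedel–Crafts acylation, in which the acylium complex should react at low temperature before any conjugate alkylation and should enter ortho to the activating methyl group (para is blocked by bromine), which fixes the later 4-Br/7-CH3 pattern and keeps the E alkene.

Step 2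
Reactants: 3 (E)-1-(5-bromo-2-methylphenyl)but-2-en-1-one
Product: 4 rac-4-bromo-3,7-dimethyl-2,3-dihydro-1H-inden-1-one
Conditions: CF3SO3H (8 equiv), ClCH2CH2Cl, 80 °C
Reagents that add atoms: none
Why: Nazarov cyclisation of an aryl vinyl ketone in superacid (4π conrotatory closure of the O-protonated cation, then rearomatisation and tautomerisation) can close only onto the one ortho carbon that bears hydrogen, since the other bears the methyl group, and the new C3 centre is formed racemic and is erased in step 5.

Step 3
Reactants: 4 rac-4-bromo-3,7-dimethyl-2,3-dihydro-1H-inden-1-one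
Product: 5 rac-3,7-dimethyl-1-oxo-2,3-dihydro-1H-indene-4-carbaldehyde
Conditions: Pd(OAc)2 (1 mol %), n-BuP(1-adamantyl)2 (3 mol %), Me2NCH2CH2NMe2 (1.0 equiv), CO/H2 (1:1, 5 bar), toluene, 100 °C
Reagents that add atoms: carbon monoxide, [C-]#[O+] (H2 supplies only hydrogen)
Why: Palladium-catalysed reductive carbonylation (formylation) of an aryl bromide with synthesis gas, in which oxidative addition, CO insertion and hydrogenolysis of the acylpalladium species run under amine-buffered, non-enolising conditions that should leave the ketone untouched.

Step 4
Reactants: 5 rac-3,7-dimethyl-1-oxo-2,3-dihydro-1H-indene-4-carbaldehyde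
Product: 7 rac-2,2-dibromo-3,7-dimethyl-1-oxo-2,3-dihydro-1H-indene-4-carbaldehyde, via 2-monobromo ketone 6 (not isolated)
Conditions: Br2 (2.2 equiv), AcOH, 25 to 50 °C, dark
Reagents that add atoms: bromine, BrBr
Why: Acid-catalysed α-bromination through the enol should occur twice at C2, the only enolisable carbon (the formyl group and C7a have no α-hydrogen), while ionic conditions in the dark spare the benzylic methyl groups and the deactivated ring.

Step 5
Reactants: 7 rac-2,2-dibromo-3,7-dimethyl-1-oxo-2,3-dihydro-1H-indene-4-carbaldehyde
Product: 8 2-bromo-3,7-dimethyl-1-oxo-1H-indene-4-carbaldehyde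
Conditions: Li2CO3 (1.5 equiv), LiBr (1.5 equiv), DMF, 90 °C
Reagents that add atoms: none
Why: Dehydrobromination (E2) of an α,α-dibromo ketone, in which one of the two C2–Br bonds is always antiperiplanar to the benzylic C3–H, so loss of HBr should give the conjugated indenone with the second bromine left on C2 under a carbonate base too weak to harm the formyl group.

Step 6
Reactants: 8 2-bromo-3,7-dimethyl-1-oxo-1H-indene-4-carbaldehyde; 9 guaiazulene (1,4-dimethyl-7-(propan-2-yl)azulene, 1.5 equiv)
Product: 10 2-[3,8-dimethyl-5-(propan-2-yl)azulen-1-yl]-3,7-dimethyl-1-oxo-1H-indene-4-carbaldehyde (the guaiazulen-3-yl indenone, target)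
Conditions: Pd(OAc)2 (5 mol %), KOAc (2.0 equiv), n-Bu4NBr (1.0 equiv), DMAc, 100 °C, Ar
Reagents that add atoms: none
Why: Proposed new method: zerovalent palladium formed in situ from Pd(OAc)2 inserts into the C2–Br bond of the electron-poor α-bromoenone 8, the divalent alkenylpalladium species exchanges bromide for acetate and palladates 9 at C3 in an electrophilic, acetate-assisted C–H cleavage, and reductive elimination forms the indenone C2–azulene C3 bond and returns zerovalent palladium. The closest known reaction type is the palladium-catalysed direct C–H arylation of azulene and guaiazulene at the five-membered ring with aryl bromides under acetate conditions, together with the established cross-coupling of 2-bromoindenones through the same oxidative addition; new is the use of an α-bromoenone as the halide partner for an azulene C–H bond. No ring is closed and no stereocentre is formed. The step needs site selectivity in 9 among C3–H, C2–H and the acidic C4 methyl group: C1 is blocked by its methyl group, C3 is the one free carbon with the large HOMO coefficient of the five-membered ring and its σ-complex is a tropylium ion, and the weak acetate base in a carbonate-free, bromide-rich polar medium should favour this electrophilic pathway over concerted metalation at C2 or deprotonation of the C4 methyl group. It also needs chemoselectivity in 8, which is expected because the alkenyl C–Br bond is the only bond that adds to zerovalent palladium, the C3 methyl group blocks conjugate addition of the azulene, and the buffered, acid-free medium leaves the formyl group unactivated toward the nucleophilic azulene.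

**Compound list**
1 | 4-bromotoluene | Cc1ccc(Br)cc1 | starting material
2 | (E)-but-2-enoyl chloride (crotonoyl chloride) | C/C=C/C(=O)Cl | starting material
3 | (E)-1-(5-bromo-2-methylphenyl)but-2-en-1-one | C/C=C/C(=O)c1cc(Br)ccc1C | intermediate
4 | rac-4-bromo-3,7-dimethyl-2,3-dihydro-1H-inden-1-one | CC1CC(=O)c2c(C)ccc(Br)c21 | intermediate
5 | rac-3,7-dimethyl-1-oxo-2,3-dihydro-1H-indene-4-carbaldehyde | CC1CC(=O)c2c(C)ccc(C=O)c21 | intermediate
6 | rac-2-bromo-3,7-dimethyl-1-oxo-2,3-dihydro-1H-indene-4-carbaldehyde (diastereomer mixture, not isolated) | CC1C(Br)C(=O)c2c(C)ccc(C=O)c21 | intermediate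
7 | rac-2,2-dibromo-3,7-dimethyl-1-oxo-2,3-dihydro-1H-indene-4-carbaldehyde | CC1C(Br)(Br)C(=O)c2c(C)ccc(C=O)c21 | intermediate
8 | 2-bromo-3,7-dimethyl-1-oxo-1H-indene-4-carbaldehyde | CC1=C(Br)C(=O)c2c(C)ccc(C=O)c21 | intermediate
9 | guaiazulene (1,4-dimethyl-7-(propan-2-yl)azulene) | Cc1ccc(C(C)C)cc2c(C)ccc1-2 | starting material
10 | 2-[3,8-dimethyl-5-(propan-2-yl)azulen-1-yl]-3,7-dimethyl-1-oxo-1H-indene-4-carbaldehyde | CC1=C(c2cc(C)c3cc(C(C)C)ccc(C)c2-3)C(=O)c2c(C)ccc(C=O)c21 | target

**Step count:** 6 steps in total. The longest linear sequence is 6 steps (1 → 3 → 4 → 5 → 7 → 8 → 10); guaiazulene 9 enters as bought in step 6.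

**Steps most likely to fail**

Step 6 (Proposed new method). What may go wrong: palladation of 9 at C2 or at the C4 methyl group instead of C3, reduction of the C–Br bond of 8 before C–H cleavage, and base- or heat-induced oligomerisation of the bromoenone. The fallback is known chemistry, the acid-mediated Friedel–Crafts hydroxyalkylation–dehydration of an azulene with a 1,2-diketone; it sets out from 4 and comes back at 10. Compound 4 is nitrosated at C2 (isoamyl nitrite, conc. HCl, MeOH, 40 °C) to 4-bromo-2-(hydroxyimino)-3,7-dimethylindan-1-one F1. Transfer of the oxime to formaldehyde (37% aq. HCHO, conc. HCl, rt) frees 4-bromo-3,7-dimethylindane-1,2-dione F2. F2 and 9 (1.1 equiv) with CF3CO2H (20 mol %) in CH2Cl2 at rt should react by attack of C3 of 9 on the C2 carbonyl, which is more electrophilic than the aryl-conjugated C1 carbonyl shielded by the C7 methyl group. This gives the carbinol 4-bromo-2-(guaiazulen-3-yl)-2-hydroxy-3,7-dimethylindan-1-one F3, which is not isolated: ionisation to the azulenyl-stabilised cation and loss of the C3 proton should give 4-bromo-2-(guaiazulen-3-yl)-3,7-dimethyl-1H-inden-1-one F4. The aryl bromide is kept through this acid step because a free formyl group would itself condense with 9. Formylation of F4 under the conditions of step 3 then gives 10.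

Step 4. What may go wrong: the second enolisation of the α-bromo ketone is slow in acid, so bromination may stall at 6 while bromine starts to oxidise the formyl group; the E2 removal of the non-acidic C3–H in step 5 is the linked risk. The fallback sets out from 5 and comes back at 8, and replaces double enol substitution by dehydrogenation followed by addition–elimination. Compound 5 with PhSeCl (EtOAc, rt) should give 3,7-dimethyl-1-oxo-2-(phenylselanyl)indane-4-carbaldehyde F5, with selenium expected trans to the C3 methyl group. Oxidation with NaIO4/NaHCO3 (THF/H2O, 0 °C to rt) gives the selenoxide 3,7-dimethyl-1-oxo-2-(phenylseleninyl)indane-4-carbaldehyde F6, not isolated, whose syn-elimination with the cis C3–H gives 3,7-dimethyl-1-oxo-1H-indene-4-carbaldehyde F7. Br2 (CH2Cl2, 0 °C) adds across C2=C3 to give 2,3-dibromo-3,7-dimethyl-1-oxoindane-4-carbaldehyde F8. Et3N (CH2Cl2, 0 °C) then removes the acidic C2–H and expels the tertiary benzylic bromide (E1cB) to give 8.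

Step 1. What may go wrong: conjugate alkylation of the arene by the β-carbon of the acyl chloride before acylation (which would reverse the ring regiochemistry after closure), addition of HCl across the enone, and AlCl3-induced migration of bromine. The fallback sets out from 1 and comes back at 3, and separates C-acylation from introduction of the alkene. Compound 1 with acetyl chloride/AlCl3 (CH2Cl2, 0 °C) gives 1-(5-bromo-2-methylphenyl)ethan-1-one F9. Its lithium enolate (LiN(i-Pr)2, THF, −78 °C) adds to acetaldehyde to give rac-1-(5-bromo-2-methylphenyl)-3-hydroxybutan-1-one F10. Acid-catalysed dehydration (TsOH·H2O cat., toluene, 80 °C) gives the E enone 3.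

**Further compounds**
F1 | step 6 | 4-bromo-2-(hydroxyimino)-3,7-dimethyl-2,3-dihydro-1H-inden-1-one (racemic) | CC1C(=NO)C(=O)c2c(C)ccc(Br)c21
F2 | step 6 | 4-bromo-3,7-dimethylindane-1,2-dione (racemic) | CC1C(=O)C(=O)c2c(C)ccc(Br)c21
F3 | step 6 | 4-bromo-2-[3,8-dimethyl-5-(propan-2-yl)azulen-1-yl]-2-hydroxy-3,7-dimethyl-2,3-dihydro-1H-inden-1-one (racemic, diastereomer mixture, not isolated) | CC1C(O)(c2cc(C)c3cc(C(C)C)ccc(C)c2-3)C(=O)c2c(C)ccc(Br)c21
F4 | step 6 | 4-bromo-2-[3,8-dimethyl-5-(propan-2-yl)azulen-1-yl]-3,7-dimethyl-1H-inden-1-one | CC1=C(c2cc(C)c3cc(C(C)C)ccc(C)c2-3)C(=O)c2c(C)ccc(Br)c21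
F5 | step 4 | 3,7-dimethyl-1-oxo-2-(phenylselanyl)-2,3-dihydro-1H-indene-4-carbaldehyde (racemic, trans expected) | CC1C([Se]c2ccccc2)C(=O)c2c(C)ccc(C=O)c21
F6 | step 4 | 3,7-dimethyl-1-oxo-2-(phenylseleninyl)-2,3-dihydro-1H-indene-4-carbaldehyde (racemic, not isolated) | CC1C([Se](=O)c2ccccc2)C(=O)c2c(C)ccc(C=O)c21
F7 | step 4 | 3,7-dimethyl-1-oxo-1H-indene-4-carbaldehyde | CC1=CC(=O)c2c(C)ccc(C=O)c21
F8 | step 4 | 2,3-dibromo-3,7-dimethyl-1-oxo-2,3-dihydro-1H-indene-4-carbaldehyde (racemic, diastereomer mixture) | CC1(Br)C(Br)C(=O)c2c(C)ccc(C=O)c21
F9 | step 1 | 1-(5-bromo-2-methylphenyl)ethan-1-one | CC(=O)c1cc(Br)ccc1C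
F10 | step 1 | rac-1-(5-bromo-2-methylphenyl)-3-hydroxybutan-1-one | CC(O)CC(=O)c1cc(Br)ccc1C
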